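**Assumption:** the SMILES has no stereocentre and the diaryl ether axes rotate freely. The target is therefore achiral and there is no enantiomer to select. The one stereocentre met on the way (the quaternary cyclobutenone carbon) is racemic and is erased on aromatisation.

## Retrosynthetic overview
1. The target comes from one-pot cleavage of ten O-methyl groups and one O-Boc group. Rings A (2,4,6-trioxygenated), C and D (3,4,5-trioxygenated) are bought as trimethoxyaryl units. Only the pentaoxygenated central ring B is built.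
2. The ring D–O bond comes from Chan–Lam arylation of the single free OH of ring B.
3. Ring B comes from 4π-opening/6π-closure (Moore benzannulation) of a 4-alkenyl-4-silyloxycyclobutenone. Four ring carbons come from squaric acid and two from trichloroethylene.
4. The key C–C bond joins a 1-(aryloxy)vinyllithium (an acetyl anion equivalent carrying ring A) to a carbonyl carbon of a methyl aryl squarate (carrying ring C).
5. Ring order: the four-membered ring is bought as squaric acid and then expanded to ring B, the only ring formed.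

## Route

**Step 1**
Reactants: 1 2,4,6-trimethoxyphenol; 2 trichloroethylene
Product: 4 2-[(E)-1,2-dichloroethenoxy]-1,3,5-trimethoxybenzene, via dichloroacetylene 3 (not isolated)
Conditions: K2CO3 (3 equiv), 2 (2 equiv), DMF, 70 °C, Ar, 16 h
Reagents that add atoms: none
Why: K2CO3 eliminates HCl from 2 to give dichloroacetylene, and the phenoxide adds to it in anti fashion (nucleophilic alkyne addition, dichlorovinyl ether synthesis), which gives only the E isomer and needs no oxidising metal that would attack this electron-rich phenol.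

**Step 2**
Reactants: 4 2-[(E)-1,2-dichloroethenoxy]-1,3,5-trimethoxybenzene
Product: 8 tributyl[1-(2,4,6-trimethoxyphenoxy)ethenyl]stannane, via chloroethynyl aryl ether 5 (not isolated), via lithium aryloxyacetylide 6 (not isolated), via ethynyl aryl ether 7 (not isolated)
Conditions: n-BuLi (2.2 equiv), THF, −78 → −40 °C; H2O, −78 °C, extractive work-up, crude 7 used at once; Bu3SnH (1.1 equiv), Pd(PPh3)4 (2 mol %), THF, 0 °C → rt
Reagents that add atoms: tributyltin hydride, CCCC[SnH](CCCC)CCCC; n-butyllithium, [Li]CCCC (its Li stays only in 6)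
Why: Deprotonation/β-elimination to 5 and Cl–Li exchange give acetylide 6 (ynol ether synthesis from dichlorovinyl ethers), the water quench also erases any stray ring lithiation, and Pd(0)-catalysed syn-hydrostannation of an O-substituted terminal alkyne puts tin on the oxygen-bearing carbon.

**Step 3**
Reactants: 9 squaric acid; 10 3,4,5-trimethoxyphenol
Product: 13 3-methoxy-4-(3,4,5-trimethoxyphenoxy)cyclobut-3-ene-1,2-dione, via squaryl dichloride 11 (not isolated), via 3-chloro-4-methoxycyclobutenedione 12 (not isolated)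
Conditions: (COCl)2 (2.5 equiv), DMF (cat.), ClCH2CH2Cl, 55 °C, then evaporate; MeOH (1.0 equiv), CH2Cl2, −20 °C → rt, Ar purge; 10 (1.0 equiv), i-Pr2NEt (1.1 equiv), −40 → 0 °C
Reagents that add atoms: methanol, CO; oxalyl chloride, O=C(Cl)C(=O)Cl (its Cl stays only in 11 and 12)
Why: Vilsmeier-type chlorination is followed by two addition–elimination steps at a vinylogous acid chloride, in which the first methoxy group deactivates the remaining chloride enough to stop at 12, and the phenoxide, added last, expels chloride and not the much poorer leaving group methoxide.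

**Step 4 (key step)**
Reactants: 8 tributyl[1-(2,4,6-trimethoxyphenoxy)ethenyl]stannane; 13 3-methoxy-4-(3,4,5-trimethoxyphenoxy)cyclobut-3-ene-1,2-dione
Product: 16 (±)-3-methoxy-2-(3,4,5-trimethoxyphenoxy)-4-[1-(2,4,6-trimethoxyphenoxy)ethenyl]-4-(trimethylsilyloxy)cyclobut-2-en-1-one, via 1-(aryloxy)vinyllithium 14 (not isolated), via lithium alkoxide adduct 15 (not isolated)
Conditions: 8, n-BuLi (1.0 equiv), THF, −78 °C, 20 min; cannulate into 13 (1.05 equiv), THF, −78 °C, 30 min; TMSCl (1.5 equiv), −78 → 0 °C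
Reagents that add atoms: chlorotrimethylsilane, C[Si](C)(C)Cl; n-butyllithium, [Li]CCCC (its Li stays only in 14 and 15)
Why: Sn–Li exchange at −78 °C is faster than any metalation of the trimethoxyaryl ring and frees 14, an acetyl anion equivalent, which adds 1,2 to the squarate (organolithium–squarate addition of the Moore–Liebeskind type) at the carbonyl next to C–OMe, since that C=O is conjugated only to the weaker aryloxy donor and is less shielded, so two carbonyl-level carbons are joined; the new quaternary centre is racemic and disappears in step 5.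

**Step 5**
Reactants: 16 (±)-silyloxy cyclobutenone
Product: 20 tert-butyl [4-hydroxy-3-methoxy-2-(3,4,5-trimethoxyphenoxy)-5-(2,4,6-trimethoxyphenoxy)phenyl] carbonate, via dienylketene 17 (not isolated), via silyloxyphenol 18 (not isolated), via silylated Boc carbonate 19 (not isolated)
Conditions: toluene, 110 °C, Ar, 2 h; cool to rt, Boc2O (1.2 equiv), DMAP (10 mol %), 1 h; 1 M aq HCl/THF, 0 °C, 15 min
Reagents that add atoms: di-tert-butyl dicarbonate, CC(C)(C)OC(=O)OC(=O)OC(C)(C)C
Why: In this Moore benzannulation, conrotatory 4π opening turns the silyloxy group outward and the alkenyl group inward, dienylketene 17 closes by 6π electrocyclisation and tautomerises to 18 in which only the ketene-derived OH is free, so Boc2O marks that oxygen and dilute acid then removes the labile aryl TMS ether to bare the one OH that must carry ring D; no stereocentre is left.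

**Step 6**
Reactants: 20 tert-butyl aryl carbonate with one free OH; 21 3,4,5-trimethoxyphenylboronic acid
Product: 22 tert-butyl [3-methoxy-2,4-bis(3,4,5-trimethoxyphenoxy)-5-(2,4,6-trimethoxyphenoxy)phenyl] carbonate
Conditions: 21 (2.5 equiv), Cu(OAc)2 (2 equiv), pyridine (5 equiv), 4 Å MS, CH2Cl2, dry air, rt, 48 h
Reagents that add atoms: none
Why: Chan–Lam oxidative O-arylation runs at room temperature, accepts 2,6-disubstituted phenols when the boronic acid is unhindered as here, and its weak base (pyridine) leaves the aryl carbonate and all ethers untouched.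

**Step 7**
Reactants: 22 fully protected tetramer
Product: 23 2,4-bis(3,4,5-trihydroxyphenoxy)-5-(2,4,6-trihydroxyphenoxy)benzene-1,3-diol (CNP0304743.0)
Conditions: BBr3 (20 equiv), CH2Cl2, −78 °C → rt, Ar, 18 h; ice-water; EtOAc; Sephadex LH-20 (degassed MeOH)
Reagents that add atoms: none
Why: Lewis-acid ether cleavage with BBr3 breaks alkyl–O bonds only (SN2 of bromide at methyl, ionisation of tert-butyl with loss of CO2), while the three aryl–O–aryl bonds have no cleavable sp3 carbon and survive, and the acidic, oxygen-free work-up protects the pyrogallol units.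

## Compound list
1 | 2,4,6-trimethoxyphenol | COc1cc(OC)c(O)c(OC)c1 | starting material
2 | trichloroethylene | ClC=C(Cl)Cl | starting material
3 | dichloroacetylene | ClC#CCl | intermediate
4 | 2-[(E)-1,2-dichloroethenoxy]-1,3,5-trimethoxybenzene | Cl/C=C(/Cl)Oc1c(OC)cc(OC)cc1OC | intermediate
5 | 2-(chloroethynyloxy)-1,3,5-trimethoxybenzene | ClC#COc1c(OC)cc(OC)cc1OC | intermediate
6 | lithium (2,4,6-trimethoxyphenoxy)acetylide | [Li]C#COc1c(OC)cc(OC)cc1OC | intermediate
7 | 2-(ethynyloxy)-1,3,5-trimethoxybenzene | C#COc1c(OC)cc(OC)cc1OC | intermediate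
8 | tributyl[1-(2,4,6-trimethoxyphenoxy)ethenyl]stannane | C=C(Oc1c(OC)cc(OC)cc1OC)[Sn](CCCC)(CCCC)CCCC | intermediate
9 | squaric acid | OC1=C(O)C(=O)C1=O | starting material
10 | 3,4,5-trimethoxyphenol | COc1cc(O)cc(OC)c1OC | starting material
11 | squaryl dichloride (3,4-dichlorocyclobut-3-ene-1,2-dione) | ClC1=C(Cl)C(=O)C1=O | intermediate
12 | 3-chloro-4-methoxycyclobut-3-ene-1,2-dione | COC1=C(Cl)C(=O)C1=O | intermediate
13 | 3-methoxy-4-(3,4,5-trimethoxyphenoxy)cyclobut-3-ene-1,2-dione | COC1=C(Oc2cc(OC)c(OC)c(OC)c2)C(=O)C1=O | intermediate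
14 | 1-(2,4,6-trimethoxyphenoxy)vinyllithium | [Li]C(=C)Oc1c(OC)cc(OC)cc1OC | intermediate
15 | lithium alkoxide of the 1,2-adduct (racemic) | [Li]OC1(C(=C)Oc2c(OC)cc(OC)cc2OC)C(OC)=C(Oc2cc(OC)c(OC)c(OC)c2)C1=O | intermediate
16 | (±)-3-methoxy-2-(3,4,5-trimethoxyphenoxy)-4-[1-(2,4,6-trimethoxyphenoxy)ethenyl]-4-(trimethylsilyloxy)cyclobut-2-en-1-one | C[Si](C)(C)OC1(C(=C)Oc2c(OC)cc(OC)cc2OC)C(OC)=C(Oc2cc(OC)c(OC)c(OC)c2)C1=O | intermediate
17 | (Z)-dienylketene from ring opening of 16 | O=C=C(Oc1cc(OC)c(OC)c(OC)c1)/C(OC)=C(/O[Si](C)(C)C)C(=C)Oc1c(OC)cc(OC)cc1OC | intermediate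
18 | 3-methoxy-2-(3,4,5-trimethoxyphenoxy)-5-(2,4,6-trimethoxyphenoxy)-4-(trimethylsilyloxy)phenol | Oc1cc(Oc2c(OC)cc(OC)cc2OC)c(O[Si](C)(C)C)c(OC)c1Oc1cc(OC)c(OC)c(OC)c1 | intermediate
19 | tert-butyl carbonate of 18 | CC(C)(C)OC(=O)Oc1cc(Oc2c(OC)cc(OC)cc2OC)c(O[Si](C)(C)C)c(OC)c1Oc1cc(OC)c(OC)c(OC)c1 | intermediate
20 | tert-butyl [4-hydroxy-3-methoxy-2-(3,4,5-trimethoxyphenoxy)-5-(2,4,6-trimethoxyphenoxy)phenyl] carbonate | CC(C)(C)OC(=O)Oc1cc(Oc2c(OC)cc(OC)cc2OC)c(O)c(OC)c1Oc1cc(OC)c(OC)c(OC)c1 | intermediate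
21 | 3,4,5-trimethoxyphenylboronic acid | COc1cc(B(O)O)cc(OC)c1OC | starting material
22 | tert-butyl [3-methoxy-2,4-bis(3,4,5-trimethoxyphenoxy)-5-(2,4,6-trimethoxyphenoxy)phenyl] carbonate | CC(C)(C)OC(=O)Oc1cc(Oc2c(OC)cc(OC)cc2OC)c(Oc2cc(OC)c(OC)c(OC)c2)c(OC)c1Oc1cc(OC)c(OC)c(OC)c1 | intermediate
23 | 2,4-bis(3,4,5-trihydroxyphenoxy)-5-(2,4,6-trihydroxyphenoxy)benzene-1,3-diol | Oc1cc(O)c(Oc2cc(O)c(Oc3cc(O)c(O)c(O)c3)c(O)c2Oc2cc(O)c(O)c(O)c2)c(O)c1 | target

## Step count and risks
Total steps: 7. Longest linear sequence: 6 (steps 1, 2, 4, 5, 6, 7). Step 3 is the side branch.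

**Step 4 (most at risk).**
- Reagent 14 is a carbenoid with a good leaving group and may lose lithium aryloxide.
- It may also displace the aryloxy group of 13, or discriminate poorly between the two carbonyls.
- The fallback sets out from 13 and keeps the same ring construction, but takes ring A off the nucleophile.
- Ethyl vinyl ether and t-BuLi (THF, −78 → 0 °C) give 1-ethoxyvinyllithium F1. This is added to 13 at −78 °C and the adduct is silylated in situ with TBSOTf to the TBS-protected ethoxyvinyl cyclobutenone F2.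
- Heating in toluene at 110 °C gives the ethoxy silyloxy phenol F3, whose only free OH is now the ring-A position.
- Ullmann coupling with commercial 2-iodo-1,3,5-trimethoxybenzene (CuI, picolinic acid, K3PO4, DMSO, 90 °C) gives the ring-A ether F4, and TBAF frees the hindered phenol F5.
- Arylation with 21 as in step 6 gives the fully alkylated tetramer F6. BBr3 as in step 7 cleaves all alkyl ethers and comes back to the route at 23.

**Step 6.**
- The OH of 20 sits between OMe and a bulky 2,6-dimethoxyaryloxy group, and the phenol is oxidisable by Cu(II)/O2.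
- The fallback sets out from 20 and replaces copper by metal-free ligand coupling on iodine(III).
- Commercial 5-iodo-1,2,3-trimethoxybenzene is converted in one pot (mCPBA, TsOH·H2O, MeCN; then 1,3,5-trimethoxybenzene) into (3,4,5-trimethoxyphenyl)(2,4,6-trimethoxyphenyl)iodonium tosylate F7.
- The potassium phenoxide of 20 (t-BuOK, THF, 0 → 40 °C) takes over the less electron-rich 3,4,5-trimethoxyphenyl group, while the 2,4,6-trimethoxyphenyl group acts as the non-transferred ligand. This comes back at 22.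

**Step 2.**
- Aryl ethynyl ether 7 polymerises easily.
- The hydrostannation may also give some β-stannane.
- The fallback sets out from crude 7 and lets ionic chemistry fix the regiochemistry.
- HI made in situ (TMSCl, NaI, 0.5 equiv H2O, MeCN, −20 °C) protonates the terminal carbon, and iodide adds to the ketenium carbon to give 1-iodoethenyl 2,4,6-trimethoxyphenyl ether F8.
- I–Li exchange (t-BuLi, 2 equiv, Et2O, −78 °C) comes back to the route at 14, which is used as in step 4.

## Further compounds
F1 | step 4 | 1-ethoxyvinyllithium | [Li]C(=C)OCC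
F2 | step 4 | TBS-protected ethoxyvinyl cyclobutenone, (±)-4-(tert-butyldimethylsilyloxy)-4-(1-ethoxyethenyl)-3-methoxy-2-(3,4,5-trimethoxyphenoxy)cyclobut-2-en-1-one | CCOC(=C)C1(O[Si](C)(C)C(C)(C)C)C(OC)=C(Oc2cc(OC)c(OC)c(OC)c2)C1=O
F3 | step 4 | ethoxy silyloxy phenol, 4-(tert-butyldimethylsilyloxy)-5-ethoxy-3-methoxy-2-(3,4,5-trimethoxyphenoxy)phenol | CCOc1cc(O)c(Oc2cc(OC)c(OC)c(OC)c2)c(OC)c1O[Si](C)(C)C(C)(C)C
F4 | step 4 | ring-A ether, 2,4,6-trimethoxyphenyl ether of F3 | CCOc1cc(Oc2c(OC)cc(OC)cc2OC)c(Oc2cc(OC)c(OC)c(OC)c2)c(OC)c1O[Si](C)(C)C(C)(C)C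
F5 | step 4 | hindered phenol, 6-ethoxy-2-methoxy-3-(3,4,5-trimethoxyphenoxy)-4-(2,4,6-trimethoxyphenoxy)phenol | CCOc1cc(Oc2c(OC)cc(OC)cc2OC)c(Oc2cc(OC)c(OC)c(OC)c2)c(OC)c1O
F6 | step 4 | fully alkylated tetramer, 1-ethoxy-3-methoxy-2,4-bis(3,4,5-trimethoxyphenoxy)-5-(2,4,6-trimethoxyphenoxy)benzene | CCOc1cc(Oc2c(OC)cc(OC)cc2OC)c(Oc2cc(OC)c(OC)c(OC)c2)c(OC)c1Oc1cc(OC)c(OC)c(OC)c1
F7 | step 6 | (3,4,5-trimethoxyphenyl)(2,4,6-trimethoxyphenyl)iodonium tosylate | COc1cc(OC)c([I+]c2cc(OC)c(OC)c(OC)c2)c(OC)c1.Cc1ccc(S(=O)(=O)[O-])cc1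
F8 | step 2 | 1-iodoethenyl 2,4,6-trimethoxyphenyl ether | C=C(I)Oc1c(OC)cc(OC)cc1OC
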